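**Retrosynthetic overview**
1. The target is (2S)-7-hydroxy-4'-methoxy-6,8-diprenylflavanone; the last step only frees the 7-OH from MOM ether 10.
2. Key disconnection: the bond between C-3 and C-4 of the pyranone (ring C). Forward, a rhodium/chiral bisphosphine catalysed intramolecular hydroacylation adds the formyl C–H of salicylaldehyde 9 across its own aryl enol ether, closing ring C and setting C-2 in one event from an achiral, open-chain isomer of 10.
3. Enabling feature: C-4 is an aryl ketone carbon ortho to O-1 on ring A, C-3 is an unsubstituted CH2, and C-2 (the only stereocentre) carries O-1 and the anisyl ring B. Hence an enol ether in which O-1 and the anisyl group sit on C-2 and C-3 is the terminal CH2, plus a formyl group at C-4, is the exact hydroacylation precursor.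
4. Enol ether 9 comes from phenol 5 by Mitsunobu O-alkylation with bromohydrin 7 and base-induced loss of HBr. Phenol 5 comes from 2,4-dihydroxybenzaldehyde by dibromination, 4-O-MOM protection and twofold Stille prenylation.
5. Ring order: rings A and B are bought; ring C is the only ring formed, in step 7.

Key step: step 7

Assumption: the sense of induction of the rhodium catalyst on an aryl enol ether is not established, so the bisphosphine antipode that delivers the (2S) product is to be used.

**Step 1**
Reactants: 1 2,4-dihydroxybenzaldehyde
Product: 2 3,5-dibromo-2,4-dihydroxybenzaldehyde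
Conditions: Br2 (2.1 equiv), AcOH, rt
Reagents that add atoms: bromine, BrBr
Why: Electrophilic aromatic bromination is directed by both hydroxyl groups to C-3 (between them) and C-5 (ortho to the 4-OH, para to the 2-OH), while C-6 is meta to both and stays free, so two equivalents of bromine should give the 3,5-dibromide.

**Step 2**
Reactants: 2 3,5-dibromo-2,4-dihydroxybenzaldehyde
Product: 3 3,5-dibromo-2-hydroxy-4-(methoxymethoxy)benzaldehyde
Conditions: MOMCl (1.05 equiv), K2CO3 (1.1 equiv), acetone, 0 °C to rt
Reagents that add atoms: chloromethyl methyl ether, COCCl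
Why: Williamson-type O-alkylation with one equivalent of MOMCl should go to the 4-OH, which is the more acidic phenol (para to the formyl group, between two bromines) and is not tied up in the hydrogen bond that holds the 2-OH to the formyl oxygen.

**Step 3**
Reactants: 3 3,5-dibromo-2-hydroxy-4-(methoxymethoxy)benzaldehyde; 4 tributyl(3-methylbut-2-en-1-yl)stannane (2.6 equiv)
Product: 5 2-hydroxy-4-(methoxymethoxy)-3,5-bis(3-methylbut-2-en-1-yl)benzaldehyde
Conditions: Pd(PPh3)4 (10 mol %), DMF, 100 °C
Reagents that add atoms: none
Why: Twofold Stille coupling, in which zerovalent palladium inserts into each C–Br bond, the allylic stannane transmetalates and reductive elimination through the less hindered primary terminus of the prenyl palladium species should deliver the linear prenyl groups, while the neutral conditions leave the aldehyde, the free phenol and the MOM ether untouched.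

**Step 4**
Reactants: 6 2-bromo-1-(4-methoxyphenyl)ethan-1-one
Product: 7 racemic 2-bromo-1-(4-methoxyphenyl)ethan-1-ol
Conditions: NaBH4, MeOH, 0 °C
Reagents that add atoms: none
Why: Borohydride reduction of the α-bromo ketone at 0 °C should give the racemic bromohydrin without closure to the epoxide.

**Step 5**
Reactants: 5 2-hydroxy-4-(methoxymethoxy)-3,5-bis(3-methylbut-2-en-1-yl)benzaldehyde; 7 racemic 2-bromo-1-(4-methoxyphenyl)ethan-1-ol
Product: 8 racemic 2-[2-bromo-1-(4-methoxyphenyl)ethoxy]-4-(methoxymethoxy)-3,5-bis(3-methylbut-2-en-1-yl)benzaldehyde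
Conditions: PPh3, DIAD, THF, 0 °C to rt
Reagents that add atoms: none
Why: Mitsunobu etherification, in which the salicylaldehyde-type phenol is acidic enough to protonate the betaine and the p-methoxybenzylic alkoxyphosphonium ion is a very reactive electrophile at the benzylic carbon, so the aryl ether should form; the configuration of this carbon is of no concern because it becomes sp2 in step 6.

**Step 6**
Reactants: 8 racemic 2-[2-bromo-1-(4-methoxyphenyl)ethoxy]-4-(methoxymethoxy)-3,5-bis(3-methylbut-2-en-1-yl)benzaldehyde
Product: 9 2-{[1-(4-methoxyphenyl)ethenyl]oxy}-4-(methoxymethoxy)-3,5-bis(3-methylbut-2-en-1-yl)benzaldehyde (achiral)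
Conditions: KOtBu (1.5 equiv), THF, 0 °C
Reagents that add atoms: none
Why: Base-induced dehydrobromination (bimolecular β-elimination) of a β-bromo ether, in which the only β-hydrogen is the benzylic α-aryloxy C–H, so only the 1,1-disubstituted aryl enol ether can form, and the non-enolisable aldehyde, the MOM ether and the prenyl groups are inert to KOtBu at 0 °C.

**Step 7**
Reactants: 9 2-{[1-(4-methoxyphenyl)ethenyl]oxy}-4-(methoxymethoxy)-3,5-bis(3-methylbut-2-en-1-yl)benzaldehyde
Product: 10 (2S)-7-(methoxymethoxy)-2-(4-methoxyphenyl)-6,8-bis(3-methylbut-2-en-1-yl)-2,3-dihydro-4H-chromen-4-one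
Conditions: [Rh(cod)Cl]2 (2.5 mol %), DTBM-SEGPHOS (5.5 mol %, the one antipode that delivers (2S)-10), Na[B(3,5-(CF3)2C6H3)4] (5 mol %), 1,4-dioxane, 60 °C, acid-free glassware
Reagents that add atoms: none
Why: Proposed new method: a cationic monovalent rhodium bisphosphine complex should insert into the formyl C–H bond of 9 to give a trivalent rhodium acyl hydride held next to the enol ether by the ortho oxygen tether, the hydride should then migrate to the internal alkene carbon (the future C-2) to give a seven-membered acyl alkyl rhodacycle, and C–C reductive elimination should form the bond between C-3 and C-4. The closest known reaction type is the rhodium/chiral bisphosphine catalysed endo-selective intramolecular hydroacylation of 1,1-disubstituted alkenes carried on ortho-allylbenzaldehydes and on N-vinyl or N-allyl heteroaryl carbaldehydes, which gives benzo-fused ketones with a β stereocentre; what is new is an aryl enol ether as the alkene partner. Ring C is closed in the 6-endo-trig mode, the acyl carbon going to the terminal CH2. The stereocentre at C-2 arises in the hydride insertion step and is controlled by the chiral bisphosphine on rhodium, which selects the enantiotopic face of the enol ether, and the neutral conditions cannot racemise it by retro-oxa-Michael opening. The step needs endo over exo closure and hydroacylation over decarbonylation, β-aryloxy elimination and alkene isomerisation; the 1,1-disubstitution forces the exo path through a tertiary alkyl rhodium species, the enol ether has no allylic hydrogen and cannot isomerise, and the two prenyl groups are trisubstituted alkenes on positions that cannot reach the acyl rhodium centre.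

**Step 8**
Reactants: 10 (2S)-7-(methoxymethoxy)-2-(4-methoxyphenyl)-6,8-bis(3-methylbut-2-en-1-yl)-2,3-dihydro-4H-chromen-4-one
Product: 11 (2S)-7-hydroxy-2-(4-methoxyphenyl)-6,8-bis(3-methylbut-2-en-1-yl)-2,3-dihydro-4H-chromen-4-one (the target)
Conditions: HCl (3 M aq.), MeOH, 40 °C
Reagents that add atoms: none
Why: Acid-catalysed cleavage of the MOM acetal with transfer of its CH2 unit to methanol should free the 7-OH under conditions that are standard for prenylated flavonoids, dilute acid being too weak to cyclise the ortho prenyl groups onto the phenol and unable to open the flavanone by the base-mediated retro-oxa-Michael path that would racemise C-2.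

**Compound list**
1 | 2,4-dihydroxybenzaldehyde | O=Cc1ccc(O)cc1O | starting material
2 | 3,5-dibromo-2,4-dihydroxybenzaldehyde | O=Cc1cc(Br)c(O)c(Br)c1O | intermediate
3 | 3,5-dibromo-2-hydroxy-4-(methoxymethoxy)benzaldehyde | O=Cc1cc(Br)c(OCOC)c(Br)c1O | intermediate
4 | tributyl(3-methylbut-2-en-1-yl)stannane | CCCC[Sn](CCCC)(CCCC)CC=C(C)C | starting material
5 | 2-hydroxy-4-(methoxymethoxy)-3,5-bis(3-methylbut-2-en-1-yl)benzaldehyde | O=Cc1cc(CC=C(C)C)c(OCOC)c(CC=C(C)C)c1O | intermediate
6 | 2-bromo-1-(4-methoxyphenyl)ethan-1-one | COc1ccc(cc1)C(=O)CBr | starting material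
7 | racemic 2-bromo-1-(4-methoxyphenyl)ethan-1-ol | COc1ccc(cc1)C(O)CBr | intermediate
8 | racemic 2-[2-bromo-1-(4-methoxyphenyl)ethoxy]-4-(methoxymethoxy)-3,5-bis(3-methylbut-2-en-1-yl)benzaldehyde | COc1ccc(cc1)C(CBr)Oc1c(C=O)cc(CC=C(C)C)c(OCOC)c1CC=C(C)C | intermediate
9 | 2-{[1-(4-methoxyphenyl)ethenyl]oxy}-4-(methoxymethoxy)-3,5-bis(3-methylbut-2-en-1-yl)benzaldehyde | COc1ccc(cc1)C(=C)Oc1c(C=O)cc(CC=C(C)C)c(OCOC)c1CC=C(C)C | intermediate
10 | (2S)-7-(methoxymethoxy)-2-(4-methoxyphenyl)-6,8-bis(3-methylbut-2-en-1-yl)-2,3-dihydro-4H-chromen-4-one | COc1ccc([C@@H]2CC(=O)c3cc(CC=C(C)C)c(OCOC)c(CC=C(C)C)c3O2)cc1 | intermediate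
11 | (2S)-7-hydroxy-2-(4-methoxyphenyl)-6,8-bis(3-methylbut-2-en-1-yl)-2,3-dihydro-4H-chromen-4-one | COc1ccc([C@@H]2CC(=O)c3cc(CC=C(C)C)c(O)c(CC=C(C)C)c3O2)cc1 | target

**Step count and risks**
Total steps: 8. Longest linear sequence: 7 steps (steps 1, 2, 3, 5, 6, 7, 8); step 4 is a one-step side branch.

Step 7 (Proposed new method). The acyl rhodium hydride may lose CO before the alkene inserts. The alkyl rhodium intermediate may undergo β-aryloxy elimination with loss of the tether. Closure may occur in the 5-exo sense, rhodium hydride may move the prenyl double bonds, facial selectivity at the new stereocentre may be poor, or adventitious acid may hydrolyse the enol ether. The fallback uses known chemistry and sets out from compound 5. Addition of HC≡CMgBr (3 equiv, THF, 0 °C) to the aldehyde should give 1-[2-hydroxy-4-(methoxymethoxy)-3,5-bis(3-methylbut-2-en-1-yl)phenyl]prop-2-yn-1-ol F1. Oxidation with MnO2 (CH2Cl2, rt) should give 1-[2-hydroxy-4-(methoxymethoxy)-3,5-bis(3-methylbut-2-en-1-yl)phenyl]prop-2-yn-1-one F2. Amine-mediated 6-endo cyclisation of the phenol onto the ynone (Et2NH, EtOH, rt to 60 °C) should give 7-(methoxymethoxy)-6,8-bis(3-methylbut-2-en-1-yl)-4H-chromen-4-one F3. Asymmetric conjugate addition of 4-methoxyphenylboronic acid to this chromone, catalysed by divalent palladium with a chiral pyridine-oxazoline ligand (Pd(OCOCF3)2, the t-BuPyOx enantiomer that leads to the (2S) series, NH4PF6, H2O, ClCH2CH2Cl, 60 °C), then sets the stereocentre and comes back to the route at compound 10.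

Step 3. The second coupling at the bromide on C-3, which sits between two oxygen substituents, may stall. Coupling may occur through the tertiary terminus of the prenyl unit to give 1,1-dimethylallyl isomers, or the acidic phenol may protodestannylate the reagent. The fallback avoids cross-coupling and sets out from compound 1. Direct twofold C-alkylation of the resorcinol phenoxide with 1-bromo-3-methylbut-2-ene (aq. KOH, rt) should give 2,4-dihydroxy-3,5-bis(3-methylbut-2-en-1-yl)benzaldehyde F4 in one step, though with modest efficiency expected because O-alkylation and monoalkylation compete. Selective 4-O-protection (MOMCl, K2CO3, acetone) then comes back to the route at compound 5, bypassing steps 1 to 3.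

Step 5. The p-methoxybenzylic alkoxyphosphonium ion may ionise and then eliminate or be captured by the hydrazide, since the phenol is hindered and hydrogen-bonded. The fallback forms the C(sp2)–O bond directly and sets out from compound 5. A Chan–Lam coupling with 2-[1-(4-methoxyphenyl)ethenyl]-4,4,5,5-tetramethyl-1,3,2-dioxaborolane (Cu(OAc)2, pyridine, 4 Å molecular sieves, air, CH2Cl2, rt) would give the aryl enol ether in one operation and come back to the route at compound 9, bypassing bromo ether 8 and step 6; it makes no new compound (F0).

**Further compounds**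
F1 | step 7 | racemic 1-[2-hydroxy-4-(methoxymethoxy)-3,5-bis(3-methylbut-2-en-1-yl)phenyl]prop-2-yn-1-ol | C#CC(O)c1cc(CC=C(C)C)c(OCOC)c(CC=C(C)C)c1O
F2 | step 7 | 1-[2-hydroxy-4-(methoxymethoxy)-3,5-bis(3-methylbut-2-en-1-yl)phenyl]prop-2-yn-1-one | C#CC(=O)c1cc(CC=C(C)C)c(OCOC)c(CC=C(C)C)c1O
F3 | step 7 | 7-(methoxymethoxy)-6,8-bis(3-methylbut-2-en-1-yl)-4H-chromen-4-one | O=c1ccoc2c(CC=C(C)C)c(OCOC)c(CC=C(C)C)cc12
F4 | step 3 | 2,4-dihydroxy-3,5-bis(3-methylbut-2-en-1-yl)benzaldehyde | O=Cc1cc(CC=C(C)C)c(O)c(CC=C(C)C)c1O
F0 | step 5 | none | none
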